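Assumption: the SMILES is read literally, i.e. a labd-7-ene whose A/B fusion is cis (H-5 and the 10-methyl syn; 2S,5R,9R,10S,13R), and enantiopure (R)-(+)-α-ionone is taken as a purchasable starting material.

## Structural features

The target is a labdane-type diterpenoid acid (labdane numbering throughout). Ring A (C1–C5, C10) carries the gem-dimethyl carbon C4, the angular methyl on C10 and a (Z)-2-methylbut-2-enoate (angelate) on C2. Ring B (C5–C10) carries the C7=C8 double bond with its methyl (C17) on C8 and, on C9, the chain C11–C12–C13(CH3)–C14–C15O2H. The rings are cis-fused: H-5, the 10-methyl and H-9 are on one face (so C11 is anti to the 10-methyl) and the C2 oxygen is on the other. C5, C10 and C9 are contiguous, C10 is quaternary, and C5 sits between the fully substituted C4 and C10. C2 is isolated between two CH2 groups, and C13 is too far from the ring to be set from it, so it must be bought. Fragile groups are the angelate (Z to E isomerisation by base, nucleophiles or phosphines), the Δ7 alkene (migration under acid) and C5 whenever it is γ to an enone. The real difficulty is the cis ring junction with the quaternary C10 wedged between C5 and C9, in one enantiomer defined relative to the remote C13. The key step exploits that C10 is β to C2 (through C1) and C9 is α to C8: with carbonyl groups at C2 and C8 the C9–C10 bond is the central bond of a 1,5-diketone, so ring B can be closed last by conjugate addition of C9 to a ring A enone (C2=O, C1=C10) whose C5 already carries the tether.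

## Logic of the disconnections

**18 to 17.** The O–CH3 bond of the C15 ester is cut. The acid is carried as its methyl ester from 3 to the end because a free acid would interfere with enolates, hydride and the esterification at C2. The forward step must cleave a methyl ester without touching the angelate.

**17 to 15 and 16.** The C2–O bond is cut. The isomerisable angelate is introduced as late as possible. The 2-ketone can only be reduced from its open α-face, which gives the axial 2β-alcohol 15, so the forward esterification must invert C2 (SN2) without elimination and without Z to E isomerisation of 16.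

**15 to 14, 13 and 12.** The C2–H bond, then the C8–C17 bond, are cut, and the Δ7 alkene is traced to the 8-ketone of 12 through enol triflate 13. The 8-ketone is what makes C9 nucleophilic and correctable, so both sp2 carbons of ring B come from one carbonyl. The forward demand is enolisation of the 8-ketone towards C7 only, in preference to the 2-ketone.

**12 to 9 (key).** The C9–C10 bond is cut and ring B is opened. In one sentence: ring B is closed last by a copper hydride-triggered Mukaiyama–Michael addition of C9 of bis-enone 9 to C10 of its own ring A enone. The gain is from a bicycle with three contiguous stereocentres to a monocycle whose only ring stereocentre (C5) is bought. The forward step needs a nucleophile at C9 only, generated without base (C5 is γ to the ring enone), and a hydride that distinguishes the two enones.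

**9 to 8.** The C2=O group is removed (allylic C–H oxidation forward). The ring enone makes C5 base-sensitive, so it is installed after the base-mediated chain assembly. The forward step must oxidise only the ring allylic CH2.

**8 to 2 and 5.** The C9=C11 bond is cut (aldol condensation forward). This joins a C13 ring fragment to a C6 chain fragment that carries C13 as a bought stereocentre, and it places the enone that later releases the C9 nucleophile regiospecifically. The forward step needs the kinetic methyl enolate of 2.

**2 to 1 and 5 to 3.** The C6=C7 bond of 1 is reduced so that C5 is not vinylogously acidic during the chain assembly, and the acid terminus of 3 is lowered to the aldehyde. 1 supplies C5 and 3 supplies C13.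

## Other disconnections considered

**Alternative 1:** the first that comes to mind for a labdane is to cut C4–C5 and C9–C10 together and fold the acyclic trienoate A1 by a proton-initiated cationic bicyclization. An (E)-C5=C10 olefin in a chair–chair fold adds anti and would place H-5 anti to the 10-methyl, i.e. the trans-fused bicycle A2, the wrong junction for this target. The cis series would need the (Z)-olefin and a less ordered fold. The C2 oxygen would also sit allylic to the initiating olefin, where ionisation competes, and the position of the final double bond (Δ7 against Δ8 or exocyclic) is not controlled. The chosen plan forms only ring B and takes the cis junction from a tether.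

**Alternative 2:** cut C9–C10 and C5–C6 in a Diels–Alder reaction of diene A3 with cyclohexenone A4. The endo adduct A5 would have the right relative configuration at C5, C9 and C10. However, the dienophile is trisubstituted with a neopentyl β-carbon (C5 next to C4) and should be very sluggish. Its carbonyl ends on C1, so a 1,2-transposition to C2 costs several steps. The face of A4 cannot be controlled from the remote C13 of A3 without a chiral Lewis acid on this hindered pair. The chosen plan uses the C2 carbonyl itself as the activating group.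

**Alternative 3:** cut C9–C10 with the opposite polarity. Hydrogen-atom transfer (Fe(acac)3, PhSiH3) to the ring alkene of A6 would give a tertiary C10 radical that adds 6-endo to C9 of a chain enone and gives 7-ketone A7. C9 would then be fixed irreversibly in the radical step (β to the ketone, not correctable). The Δ7 alkene would require enolisation of the 7-ketone towards the more substituted C8, against the kinetic preference. A6 needs the chain rebuilt with its carbonyl on C7 and a preset C2 stereocentre, which is longer. The chosen plan keeps C9 enolisable and takes the alkene from the kinetic enolate.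

Key step: step 5

## Steps

Step 1
Reactants: 1 (R)-(+)-α-ionone
Product: 2 4-[(1R)-2,6,6-trimethylcyclohex-2-en-1-yl]butan-2-one
Conditions: [(Ph3P)CuH]6 (2 mol%), PhMe2SiH, t-BuOH, toluene, rt
Reagents that add atoms: none
Why: Copper hydride conjugate reduction: hydride adds to the β-carbon C6 of the disubstituted enone, t-BuOH protonates the copper enolate and the silane regenerates the hydride; the trisubstituted ring alkene and C5 are untouched, and removing C6=C7 takes C5 out of conjugation for the base steps that follow.

Step 2
Reactants: 3 (3R)-5-methoxy-3-methyl-5-oxopentanoic acid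
Product: 5 methyl (3R)-3-methyl-5-oxopentanoate, via acid chloride 4 (not isolated)
Conditions: (COCl)2, cat. DMF, CH2Cl2, 0 °C to rt; then LiAlH(O-t-Bu)3, THF, −78 °C
Reagents that add atoms: none
Why: Reduction of an acyl chloride with the hindered hydride LiAlH(O-t-Bu)3 at low temperature should stop at the aldehyde and leave the methyl ester alone; the stereocentre is β to both carbonyl groups and cannot epimerise.

Step 3
Reactants: 2 4-[(1R)-2,6,6-trimethylcyclohex-2-en-1-yl]butan-2-one; 5 methyl (3R)-3-methyl-5-oxopentanoate
Product: 8 methyl (3R,5E)-3-methyl-7-oxo-9-[(1R)-2,6,6-trimethylcyclohex-2-en-1-yl]non-5-enoate, via aldolate 6 (not isolated), via mesylate 7 (not isolated)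
Conditions: LiN(i-Pr)2, THF, −78 °C; 5, −78 °C; MsCl, Et3N, −78 to 0 °C; DBU, 0 °C to rt
Reagents that add atoms: none
Why: Aldol condensation: kinetic deprotonation of the methyl ketone at CH3 (C9) and addition to the aldehyde join C9 to C11, and mesylation of the aldolate followed by E1cB elimination should give the (E)-enone; no stereocentre is formed, and C5 and C13 are not acidic here.

Step 4
Reactants: 8 methyl (3R,5E)-3-methyl-7-oxo-9-[(1R)-2,6,6-trimethylcyclohex-2-en-1-yl]non-5-enoate
Product: 9 methyl (3R,5E)-3-methyl-7-oxo-9-[(1R)-2,6,6-trimethyl-4-oxocyclohex-2-en-1-yl]non-5-enoate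
Conditions: CrO3, 3,5-dimethylpyrazole, CH2Cl2, −20 °C
Reagents that add atoms: chromium trioxide, O=[Cr](=O)=O
Why: Allylic oxidation with the CrO3–3,5-dimethylpyrazole complex should convert the only allylic CH2 of the electron-rich ring alkene (C2) into the ketone with the double bond kept at C1=C10; the electron-poor chain enone and the ester are inert, and the non-basic medium does not enolise the new γ-stereocentre C5.

Step 5
Reactants: 9 methyl (3R,5E)-3-methyl-7-oxo-9-[(1R)-2,6,6-trimethyl-4-oxocyclohex-2-en-1-yl]non-5-enoate
Product: 12 methyl (3R)-3-methyl-5-[(1S,4aR,8aS)-5,5,8a-trimethyl-2,7-dioxodecahydronaphthalen-1-yl]pentanoate, via enol silane 10 (not isolated), via crude dione 11 (not isolated)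
Conditions: [(Ph3P)CuH]6 (3 mol%), PhMe2SiH, toluene, 0 °C to rt; then TiCl4, CH2Cl2, −78 °C; aq. NaHCO3; then DBU, toluene, 40 °C
Reagents that add atoms: none
Why: The copper hydride should add hydride to C11 of the β-monosubstituted chain enone only (the ring enone is β,β-disubstituted and flanked by C4 and C5), and σ-bond metathesis with the silane releases the (Z)-enol silane 10, so the nucleophile is created at C9 alone and without base. TiCl4 then activates the ring enone and C9 adds to C10 in an intramolecular Mukaiyama–Michael addition; the closest known reaction type is copper hydride 1,4-hydrosilylation of an enone followed by Lewis acid-mediated addition of the enol silane. Ring B closes in the 6-(enolendo)-exo-trig mode. C10 is controlled by the tether: the four-atom chain hangs from C5 on the α-face and can reach only that face of C10, so C9 and C6 end cis and the 10-methyl ends syn to H-5 (cis fusion), whereas a trans fusion would require the tether to span both faces. C9 is controlled twice: the (Z)-enol silane places C11 pseudo-equatorial in the chair-like fold of ring B, and because C9 stays α to the 8-ketone the DBU treatment should converge any 9-epimer on the isomer with C11 equatorial (C1 axial, 10-methyl equatorial on ring B), which is the required configuration. The step needs chemoselective hydride delivery and a regiospecific enol silane (no C7 enolate, no ring dienolate that would epimerise C5); both are secured by sterics and by the absence of base.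

Step 6
Reactants: 12 methyl (3R)-3-methyl-5-[(1S,4aR,8aS)-5,5,8a-trimethyl-2,7-dioxodecahydronaphthalen-1-yl]pentanoate
Product: 13 methyl (3R)-3-methyl-5-[(1S,4aR,8aS)-5,5,8a-trimethyl-7-oxo-2-{[(trifluoromethyl)sulfonyl]oxy}-1,4,4a,5,6,7,8,8a-octahydronaphthalen-1-yl]pentanoate
Conditions: KN(SiMe3)2, THF, −78 °C; PhNTf2, −78 to 0 °C
Reagents that add atoms: N-phenylbis(trifluoromethanesulfonimide), O=S(=O)(N(c1ccccc1)S(=O)(=O)C(F)(F)F)C(F)(F)F
Why: Kinetic enolate formation and O-triflation: the base should take the unhindered axial H-7, since C9 is tertiary and neopentyl and the α-hydrogens of the 2-ketone (C1, C3) are flanked by quaternary carbons with their axial members on the concave face; C9 is not deprotonated and keeps its configuration.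

Step 7
Reactants: 13 methyl (3R)-3-methyl-5-[(1S,4aR,8aS)-5,5,8a-trimethyl-7-oxo-2-{[(trifluoromethyl)sulfonyl]oxy}-1,4,4a,5,6,7,8,8a-octahydronaphthalen-1-yl]pentanoate
Product: 14 methyl (3R)-3-methyl-5-[(1R,4aR,8aS)-2,5,5,8a-tetramethyl-7-oxo-1,4,4a,5,6,7,8,8a-octahydronaphthalen-1-yl]pentanoate
Conditions: MeZnCl, Pd(PPh3)4 (5 mol%), THF, rt to 50 °C
Reagents that add atoms: methylzinc chloride, C[Zn]Cl
Why: Negishi coupling: oxidative addition of zerovalent palladium to the alkenyl triflate, transmetalation from methylzinc and reductive elimination put C17 on C8 with the double bond fixed at C7=C8; the ketone and the ester tolerate the organozinc.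

Step 8
Reactants: 14 methyl (3R)-3-methyl-5-[(1R,4aR,8aS)-2,5,5,8a-tetramethyl-7-oxo-1,4,4a,5,6,7,8,8a-octahydronaphthalen-1-yl]pentanoate
Product: 15 methyl (3R)-5-[(1R,4aR,7R,8aS)-7-hydroxy-2,5,5,8a-tetramethyl-1,4,4a,5,6,7,8,8a-octahydronaphthalen-1-yl]-3-methylpentanoate
Conditions: LiBH(s-Bu)3, THF, −78 °C; aq. NH4Cl
Reagents that add atoms: none
Why: Ketone reduction under steric approach control: the β-face of the 2-ketone is blocked by the two syn-axial methyl groups (on C4 and C10), so the bulky borohydride should attack from the α-face and give the axial 2β-alcohol (2R); ester and alkene are inert at −78 °C.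

Step 9
Reactants: 15 methyl (3R)-5-[(1R,4aR,7R,8aS)-7-hydroxy-2,5,5,8a-tetramethyl-1,4,4a,5,6,7,8,8a-octahydronaphthalen-1-yl]-3-methylpentanoate; 16 angelic acid ((2Z)-2-methylbut-2-enoic acid)
Product: 17 (2S,4aR,8R,8aS)-8-[(3R)-5-methoxy-3-methyl-5-oxopentyl]-4,4,7,8a-tetramethyl-1,2,3,4,4a,5,8,8a-octahydronaphthalen-2-yl (2Z)-2-methylbut-2-enoate
Conditions: PPh3, DIAD, toluene, 0 °C; then 15; then 16, 0 °C to rt
Reagents that add atoms: none
Why: Mitsunobu esterification: the oxyphosphonium ion of the axial alcohol is displaced by angelate from the open α-face with inversion, which should give the equatorial 2α-ester (2S); the betaine is preformed so that no free phosphine remains to isomerise the (Z)-enoate.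

Step 10
Reactants: 17 (2S,4aR,8R,8aS)-8-[(3R)-5-methoxy-3-methyl-5-oxopentyl]-4,4,7,8a-tetramethyl-1,2,3,4,4a,5,8,8a-octahydronaphthalen-2-yl (2Z)-2-methylbut-2-enoate
Product: 18 (3R)-3-methyl-5-[(1R,4aR,7S,8aS)-2,5,5,8a-tetramethyl-7-{[(2Z)-2-methylbut-2-enoyl]oxy}-1,4,4a,5,6,7,8,8a-octahydronaphthalen-1-yl]pentanoic acid
Conditions: Me3SnOH, 1,2-dichloroethane, 70 °C; then 5% aq. HCl work-up
Reagents that add atoms: trimethyltin hydroxide, C[Sn](C)(C)O
Why: Trimethyltin hydroxide should cleave the unhindered methyl ester under neutral conditions (mild ester hydrolysis), while the hindered, conjugated angelate of the secondary alcohol is retained and sees no base that could isomerise it.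

## Compound list

1 | (R)-(+)-α-ionone, (3E)-4-[(1R)-2,6,6-trimethylcyclohex-2-en-1-yl]but-3-en-2-one | CC(=O)/C=C/[C@H]1C(C)=CCCC1(C)C | starting material
2 | 4-[(1R)-2,6,6-trimethylcyclohex-2-en-1-yl]butan-2-one | CC(=O)CC[C@H]1C(C)=CCCC1(C)C | intermediate
3 | (3R)-5-methoxy-3-methyl-5-oxopentanoic acid (methyl hydrogen (R)-3-methylglutarate) | COC(=O)C[C@H](C)CC(=O)O | starting material
4 | methyl (3S)-5-chloro-3-methyl-5-oxopentanoate (acid chloride) | COC(=O)C[C@H](C)CC(=O)Cl | intermediate
5 | methyl (3R)-3-methyl-5-oxopentanoate | COC(=O)C[C@H](C)CC=O | intermediate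
6 | methyl (3R)-5-hydroxy-3-methyl-7-oxo-9-[(1R)-2,6,6-trimethylcyclohex-2-en-1-yl]nonanoate (C5 epimers, present as lithium aldolate) | COC(=O)C[C@H](C)CC(O)CC(=O)CC[C@H]1C(C)=CCCC1(C)C | intermediate
7 | methyl (3R)-5-(methanesulfonyloxy)-3-methyl-7-oxo-9-[(1R)-2,6,6-trimethylcyclohex-2-en-1-yl]nonanoate (C5 epimers) | COC(=O)C[C@H](C)CC(OS(C)(=O)=O)CC(=O)CC[C@H]1C(C)=CCCC1(C)C | intermediate
8 | methyl (3R,5E)-3-methyl-7-oxo-9-[(1R)-2,6,6-trimethylcyclohex-2-en-1-yl]non-5-enoate | COC(=O)C[C@H](C)C/C=C/C(=O)CC[C@H]1C(C)=CCCC1(C)C | intermediate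
9 | methyl (3R,5E)-3-methyl-7-oxo-9-[(1R)-2,6,6-trimethyl-4-oxocyclohex-2-en-1-yl]non-5-enoate | COC(=O)C[C@H](C)C/C=C/C(=O)CC[C@H]1C(C)=CC(=O)CC1(C)C | intermediate
10 | methyl (3R,6Z)-7-{[dimethyl(phenyl)silyl]oxy}-3-methyl-9-[(1R)-2,6,6-trimethyl-4-oxocyclohex-2-en-1-yl]non-6-enoate | COC(=O)C[C@H](C)CC/C=C(\O[Si](C)(C)c1ccccc1)CC[C@H]2C(C)=CC(=O)CC2(C)C | intermediate
11 | crude cis-fused dione, mixture of C9 epimers of 12 | O=C1CC(C)(C)[C@H]2CCC(=O)C(CC[C@@H](C)CC(=O)OC)[C@@]2(C)C1 | intermediate
12 | methyl (3R)-3-methyl-5-[(1S,4aR,8aS)-5,5,8a-trimethyl-2,7-dioxodecahydronaphthalen-1-yl]pentanoate | O=C1CC(C)(C)[C@H]2CCC(=O)[C@@H](CC[C@@H](C)CC(=O)OC)[C@@]2(C)C1 | intermediate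
13 | methyl (3R)-3-methyl-5-[(1S,4aR,8aS)-5,5,8a-trimethyl-7-oxo-2-{[(trifluoromethyl)sulfonyl]oxy}-1,4,4a,5,6,7,8,8a-octahydronaphthalen-1-yl]pentanoate | O=C1CC(C)(C)[C@H]2CC=C(OS(=O)(=O)C(F)(F)F)[C@@H](CC[C@@H](C)CC(=O)OC)[C@@]2(C)C1 | intermediate
14 | methyl (3R)-3-methyl-5-[(1R,4aR,8aS)-2,5,5,8a-tetramethyl-7-oxo-1,4,4a,5,6,7,8,8a-octahydronaphthalen-1-yl]pentanoate | O=C1CC(C)(C)[C@H]2CC=C(C)[C@@H](CC[C@@H](C)CC(=O)OC)[C@@]2(C)C1 | intermediate
15 | methyl (3R)-5-[(1R,4aR,7R,8aS)-7-hydroxy-2,5,5,8a-tetramethyl-1,4,4a,5,6,7,8,8a-octahydronaphthalen-1-yl]-3-methylpentanoate (2β-alcohol) | O[C@@H]1CC(C)(C)[C@H]2CC=C(C)[C@@H](CC[C@@H](C)CC(=O)OC)[C@@]2(C)C1 | intermediate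
16 | angelic acid, (2Z)-2-methylbut-2-enoic acid | C/C=C(/C)C(=O)O | starting material
17 | (2S,4aR,8R,8aS)-8-[(3R)-5-methoxy-3-methyl-5-oxopentyl]-4,4,7,8a-tetramethyl-1,2,3,4,4a,5,8,8a-octahydronaphthalen-2-yl (2Z)-2-methylbut-2-enoate | C/C=C(/C)C(=O)O[C@H]1CC(C)(C)[C@H]2CC=C(C)[C@@H](CC[C@@H](C)CC(=O)OC)[C@@]2(C)C1 | intermediate
18 | (3R)-3-methyl-5-[(1R,4aR,7S,8aS)-2,5,5,8a-tetramethyl-7-{[(2Z)-2-methylbut-2-enoyl]oxy}-1,4,4a,5,6,7,8,8a-octahydronaphthalen-1-yl]pentanoic acid | C/C=C(/C)C(=O)O[C@H]1CC(C)(C)[C@H]2CC=C(C)[C@@H](CC[C@@H](C)CC(=O)O)[C@@]2(C)C1 | target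

## Step count and least certain steps

Total step count: 10. Longest linear sequence: 9 steps (1 to 2 to 8 to 9 to 12 to 13 to 14 to 15 to 17 to 18, i.e. steps 1, 3, 4, 5, 6, 7, 8, 9 and 10).

**Step 5 (key).** Three things may go wrong.
- Carbon–carbon bond formation at the congested C10 may be slow, so that the enol silane is lost by protodesilylation.
- The hydride may not fully discriminate between the two enones.
- The facial preference at C9 in the closure may be poor and the thermodynamic bias in the equilibration only modest.

The fallback sets out from 2 and comes back at 12; it closes ring B before the chain is attached and sets C9 by hydrogenation. 2 is phosphorylated (LiN(i-Pr)2, ClP(O)(OEt)2, then LiN(i-Pr)2 for the 1,3-phosphorus shift) to the β-ketophosphonate F1. Allylic oxidation as in step 4 gives the ring enone F2. Cs2CO3 in MeCN closes ring B by Michael addition of the stabilised phosphonate carbanion, a base too weak to touch C5, and gives the bicyclic β-ketophosphonate F3. Horner–Wadsworth–Emmons olefination of F3 with 5 (NaH, THF) gives the exocyclic enone F4. Hydrogenation (H2, palladium on carbon, EtOAc) should deliver hydrogen to C9 from the β-face, away from the axial C1, and returns to 12.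

**Step 6.** Competing enolisation of the 2-ketone would erode the chemoselectivity and give regioisomeric triflates. The fallback sets out from 9 and comes back at 14. After hydrosilylation to 10, the cyclisation is run with catalytic Tf2NH (silyl-transfer Mukaiyama–Michael), so that the silyl group ends on the C2 oxygen and gives the 2-enol silane F5, with the 8-ketone free and the 2-ketone masked. After DBU equilibration, KN(SiMe3)2 and PhNTf2 can only enolise the 8-ketone and give the triflate F6. Negishi methylation as in step 7 gives the methylated enol silane F7. Dilute HCl in THF cleaves the enol silane and returns to 14.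

**Step 9.** Elimination from the axial oxyphosphonium ion (anti-periplanar axial hydrogens on C1 and C3) and phosphine-induced Z to E isomerisation of the angelate are the likely failures. The fallback sets out from 15 and comes back at 17. Mitsunobu inversion with 4-nitrobenzoic acid gives the 2α-(4-nitrobenzoate) F8. K2CO3 in MeOH, under which the C15 methyl ester is degenerate, gives the 2α-alcohol F9. Acylation with the mixed anhydride of 16 and 2,4,6-trichlorobenzoyl chloride (Et3N, toluene, 80 °C; Yamaguchi esterification, no phosphine and no inversion needed) returns to 17.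

**Step 10.** Partial cleavage or isomerisation of the angelate during release of the acid is the risk. The fallback sets out from 15 and comes back at 18; it frees the acid before the angelate exists. LiOH in aqueous THF gives the hydroxy acid F10. Allyl bromide and K2CO3 in DMF give the allyl ester F11. Mitsunobu esterification with 16 as in step 9 gives the angelate allyl ester F12. Pd(PPh3)4 with morpholine (zerovalent palladium) removes only the allyl group and returns to 18.

Further compounds
F1 | step 5 | diethyl {2-oxo-4-[(1R)-2,6,6-trimethylcyclohex-2-en-1-yl]butyl}phosphonate | CCOP(=O)(CC(=O)CC[C@H]1C(C)=CCCC1(C)C)OCC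
F2 | step 5 | diethyl {2-oxo-4-[(1R)-2,6,6-trimethyl-4-oxocyclohex-2-en-1-yl]butyl}phosphonate | CCOP(=O)(CC(=O)CC[C@H]1C(C)=CC(=O)CC1(C)C)OCC
F3 | step 5 | cis-fused bicyclic β-ketophosphonate: 12 with diethoxyphosphoryl in place of the chain on C9 (C9 epimers) | O=C1CC(C)(C)[C@H]2CCC(=O)C(P(=O)(OCC)OCC)[C@@]2(C)C1
F4 | step 5 | exocyclic enone: 12 with a C9=C11 double bond (E/Z mixture) | O=C1CC(C)(C)[C@H]2CCC(=O)C(=CC[C@@H](C)CC(=O)OC)[C@@]2(C)C1
F5 | step 6 | 2-[dimethyl(phenyl)silyl] enol ether (C1=C2) of dione 12 | C[Si](C)(c3ccccc3)OC1CC(C)(C)[C@H]2CCC(=O)[C@@H](CC[C@@H](C)CC(=O)OC)[C@@]2(C)C=1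
F6 | step 6 | 2-[dimethyl(phenyl)silyl] enol ether (C1=C2) of triflate 13 | C[Si](C)(c3ccccc3)OC1CC(C)(C)[C@H]2CC=C(OS(=O)(=O)C(F)(F)F)[C@@H](CC[C@@H](C)CC(=O)OC)[C@@]2(C)C=1
F7 | step 6 | 2-[dimethyl(phenyl)silyl] enol ether (C1=C2) of ketone 14 | C[Si](C)(c3ccccc3)OC1CC(C)(C)[C@H]2CC=C(C)[C@@H](CC[C@@H](C)CC(=O)OC)[C@@]2(C)C=1
F8 | step 9 | 2α-(4-nitrobenzoate) methyl ester (C2 epimer of 15, acylated) | O=C(O[C@H]1CC(C)(C)[C@H]2CC=C(C)[C@@H](CC[C@@H](C)CC(=O)OC)[C@@]2(C)C1)c1ccc(cc1)[N+](=O)[O-]
F9 | step 9 | 2α-alcohol methyl ester (C2 epimer of 15) | O[C@H]1CC(C)(C)[C@H]2CC=C(C)[C@@H](CC[C@@H](C)CC(=O)OC)[C@@]2(C)C1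
F10 | step 10 | 2β-hydroxy acid (15 with free C15 acid) | O[C@@H]1CC(C)(C)[C@H]2CC=C(C)[C@@H](CC[C@@H](C)CC(=O)O)[C@@]2(C)C1
F11 | step 10 | 2β-hydroxy allyl ester | O[C@@H]1CC(C)(C)[C@H]2CC=C(C)[C@@H](CC[C@@H](C)CC(=O)OCC=C)[C@@]2(C)C1
F12 | step 10 | 2α-angelate allyl ester (allyl ester of 18) | C/C=C(/C)C(=O)O[C@H]1CC(C)(C)[C@H]2CC=C(C)[C@@H](CC[C@@H](C)CC(=O)OCC=C)[C@@]2(C)C1
A1 | alternative 1 | methyl (3R,6E,10E,13R)-13-[(tert-butyldimethylsilyl)oxy]-3,7,11,15-tetramethylhexadeca-6,10,14-trienoate | COC(=O)C[C@H](C)CC/C=C(\C)CC/C=C(\C)C[C@@H](O[Si](C)(C)C(C)(C)C)C=C(C)C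
A2 | alternative 1 | trans-fused bicycle: 2-silyl ether methyl ester with C10 inverted relative to the target skeleton | CC(C)(C)[Si](C)(C)O[C@H]1CC(C)(C)[C@H]2CC=C(C)[C@@H](CC[C@@H](C)CC(=O)OC)[C@]2(C)C1
A3 | alternative 2 | methyl (3R,6E)-3,7-dimethylnona-6,8-dienoate | COC(=O)C[C@H](C)CC/C=C(\C)C=C
A4 | alternative 2 | 2,4,4-trimethylcyclohex-2-en-1-one | CC1=CC(C)(C)CCC1=O
A5 | alternative 2 | endo Diels–Alder adduct: cis-fused 1-oxo analogue of 14 (carbonyl on C1, C2 unoxidised) | O=C1CCC(C)(C)[C@H]2CC=C(C)[C@@H](CC[C@@H](C)CC(=O)OC)[C@@]12C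
A6 | alternative 3 | methyl (3R,6E)-9-[(1R,4S)-4-[(tert-butyldimethylsilyl)oxy]-2,6,6-trimethylcyclohex-2-en-1-yl]-3,7-dimethyl-8-oxonon-6-enoate | CC(C)(C)[Si](C)(C)O[C@H]1CC(C)(C)[C@@H](CC(=O)/C(C)=C/CC[C@@H](C)CC(=O)OC)C(C)=C1
A7 | alternative 3 | cis-fused 7-ketone: 2-silyl ether methyl ester with C7=O and C8 saturated (C8 epimers) | CC(C)(C)[Si](C)(C)O[C@H]1CC(C)(C)[C@H]2CC(=O)C(C)[C@@H](CC[C@@H](C)CC(=O)OC)[C@@]2(C)C1
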